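**Retrosynthetic overview**
1. Target 18 ⇐ triol aldehyde 15 by O-sulfation of the lone non-catechol phenol (catechol masked in the flask as a boronate); 15 ⇐ trimethoxyarene 12 by ortho-formylation and demethylation.
2. 12 ⇐ aldehyde 10 by CHO → CH3 (Wolff–Kishner). Key disconnection, C11–aryl: 10 ⇐ aldehyde 6 + aryl iodide 7, where β-C–H palladation of a transient imine gives a palladium homoenolate (nucleophilic β-carbon of the aldehyde) that is arylated.
3. The stereochemical trick: the α-methyl of 6 that is cis to 8-Me and H-10 becomes the benzylic CH2, and the formyl group later becomes the 9-methyl.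
4. 6 ⇐ diene 4 + tiglic aldehyde 5 by a catalytic enantioselective endo Diels–Alder reaction that sets all three stereocentres; 4 ⇐ 2,2-dimethylcyclohexanone 1.
5. Ring order: ring A is bought (1), ring B is formed by the [4+2] step, the arene is bought (7).

Assumption and numbering: the target is made as drawn (free aryl hydrogen sulfate; 8R,9R,10S with C4 = CMe2, C5=C6 alkene, C8 = CHMe, C9 = quaternary C, C10 = ring-fusion CH, C11 = benzylic CH2), and 1-iodo-2,4,5-trimethoxybenzene is taken as a catalogue compound.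

**Step 1**
Reactants: 1 2,2-dimethylcyclohexan-1-one; 2 vinylmagnesium bromide (CH2=CHMgBr)
Product: 3 2,2-dimethyl-1-vinylcyclohexan-1-ol (racemic)
Conditions: THF, 0 °C to rt; then H2O
Reagents that add atoms: none
Why: Grignard 1,2-addition to the ketone; the carbinol centre is racemic but is destroyed in step 2.

**Step 2**
Reactants: 3 2,2-dimethyl-1-vinylcyclohexan-1-ol
Product: 4 6,6-dimethyl-1-vinylcyclohex-1-ene
Conditions: CuSO4 (anhydrous, 20 mol%), neat, 130 °C, product distilled out
Reagents that add atoms: none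
Why: E1 dehydration of the tertiary allylic alcohol; C2 is quaternary, so only the ring CH2 can lose a proton and the conjugated diene is the only elimination product.

**Step 3**
Reactants: 4 6,6-dimethyl-1-vinylcyclohex-1-ene; 5 tiglic aldehyde, (E)-2-methylbut-2-enal
Product: 6 (1S,2R,8aR)-1,2,5,5-tetramethyl-1,2,3,5,6,7,8,8a-octahydronaphthalene-1-carbaldehyde
Conditions: (S)-tetrahydro-1-(2-methylphenyl)-3,3-diphenyl-1H,3H-pyrrolo[1,2-c][1,3,2]oxazaborole (20 mol%), Tf2NH (18 mol%), CH2Cl2, −40 to −20 °C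
Reagents that add atoms: none
Why: Catalytic enantioselective Diels–Alder reaction with a cationic oxazaborolidine; the enal β-carbon bonds to the vinyl CH2 and the α-carbon to the ring CH ("ortho" rule), the E-geometry places CHO trans to 8-Me, the endo mode places CHO trans to H-10, and the catalyst shields one face of the boron-bound s-trans enal so the diene adds to the Cα Re face (the sense I recall for α-methyl enals with the S catalyst; the R catalyst would give the antipode), which sets all three stereocentres at once.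

**Step 4**
Reactants: 6 (1S,2R,8aR)-1,2,5,5-tetramethyl-1,2,3,5,6,7,8,8a-octahydronaphthalene-1-carbaldehyde; 7 1-iodo-2,4,5-trimethoxybenzene
Product: 10 (1S,2R,8aR)-2,5,5-trimethyl-1-[(2,4,5-trimethoxyphenyl)methyl]-1,2,3,5,6,7,8,8a-octahydronaphthalene-1-carbaldehyde, via β-alanine imine 8 (not isolated), via arylated imine 9 (not isolated)
Conditions: Pd(OAc)2 (10 mol%), β-alanine (40 mol%), AgO2CCF3 (1.5 equiv), (CF3)2CHOH/AcOH 9:1, 90 °C
Reagents that add atoms: none
Why: Transient-directing-group β-C(sp3)–H arylation: the imine/carboxylate chelate steers divalent palladium to the only β-methyl group, giving a five-membered palladacycle (a palladium homoenolate) that couples with the aryl iodide by oxidative addition and reductive elimination, with AgO2CCF3 removing iodide; no stereocentre is touched, and because the arylated methyl is the one cis to 8-Me and H-10, C9 now carries its final arrangement.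

**Step 5**
Reactants: 10 (1S,2R,8aR)-2,5,5-trimethyl-1-[(2,4,5-trimethoxyphenyl)methyl]-1,2,3,5,6,7,8,8a-octahydronaphthalene-1-carbaldehyde
Product: 12 (1R,2R,8aS)-1,2,5,5-tetramethyl-1-[(2,4,5-trimethoxyphenyl)methyl]-1,2,3,5,6,7,8,8a-octahydronaphthalene, via hydrazone 11 (not isolated)
Conditions: N2H4·H2O, KOH, diethylene glycol, 130 °C then 200 °C
Reagents that add atoms: none
Why: Wolff–Kishner reduction (Huang-Minlon procedure) of the non-enolisable neopentyl aldehyde turns CHO into the 9-methyl group; aryl methyl ethers and the hindered alkene tolerate hot base, and the descriptors change only through CIP priorities.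

**Step 6**
Reactants: 12 (1R,2R,8aS)-1,2,5,5-tetramethyl-1-[(2,4,5-trimethoxyphenyl)methyl]-1,2,3,5,6,7,8,8a-octahydronaphthalene
Product: 14 2,3,6-trimethoxy-5-{[(1R,2R,8aS)-1,2,5,5-tetramethyl-1,2,3,5,6,7,8,8a-octahydronaphthalen-1-yl]methyl}benzaldehyde, via aryllithium 13 (not isolated)
Conditions: n-BuLi, TMEDA, THF, 0 °C; DMF, −78 to 0 °C; dilute aq HCl
Reagents that add atoms: N,N-dimethylformamide, CN(C)C=O
Why: Directed ortho-metalation then formylation; the ring CH flanked by two methoxy groups is the most acidic site, while the other free ring position is shielded by the neopentyl-type CH2.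

**Step 7**
Reactants: 14 2,3,6-trimethoxy-5-{[(1R,2R,8aS)-1,2,5,5-tetramethyl-1,2,3,5,6,7,8,8a-octahydronaphthalen-1-yl]methyl}benzaldehyde
Product: 15 2,3,6-trihydroxy-5-{[(1R,2R,8aS)-1,2,5,5-tetramethyl-1,2,3,5,6,7,8,8a-octahydronaphthalen-1-yl]methyl}benzaldehyde
Conditions: BBr3 (6 equiv), CH2Cl2, −78 to 0 °C; cold H2O quench; handled under argon
Reagents that add atoms: none
Why: Lewis-acid cleavage of the three aryl methyl ethers by BBr3; the phenols stay as borate esters until the cold quench, so the hindered trisubstituted alkene is not exposed to a protic acid while warm.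

**Step 8**
Reactants: 15 2,3,6-trihydroxy-5-{[(1R,2R,8aS)-1,2,5,5-tetramethyl-1,2,3,5,6,7,8,8a-octahydronaphthalen-1-yl]methyl}benzaldehyde
Product: 18 2-formyl-3,4-dihydroxy-6-{[(1R,2R,8aS)-1,2,5,5-tetramethyl-1,2,3,5,6,7,8,8a-octahydronaphthalen-1-yl]methyl}phenyl hydrogen sulfate (CNP0115595.2), via catechol phenylboronate 16 (not isolated), via sulfated phenylboronate 17 (not isolated)
Conditions: PhB(OH)2 (1.05 equiv), 4 Å MS, THF, rt; then SO3·pyridine (3 equiv), pyridine, 40 °C; then H2O, 0 °C; Dowex 50W (H+ form), cold MeOH/H2O, lyophilise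
Reagents that add atoms: sulfur trioxide–pyridine complex, [O-]S(=O)(=O)[n+]1ccccc1
Why: Proposed new method: phenylboronic acid condenses only with the ortho-dihydroxy pair to a five-membered boronate, so the single remaining phenol (para to one catechol oxygen, next to CHO) is the only site SO3·pyridine can sulfate, and water then hydrolyses the boronate while the aryl sulfate survives and cation exchange gives the free acid; the closest known reaction types are boronate masking of 1,2-diols during O-sulfation or acylation of other hydroxyls and SO3·amine O-sulfation of phenols.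

**Compound list**
1 | 2,2-dimethylcyclohexan-1-one | CC1(C)CCCCC1=O | starting material
2 | vinylmagnesium bromide | C=C[Mg]Br | starting material
3 | 2,2-dimethyl-1-vinylcyclohexan-1-ol (racemic) | CC1(C)CCCCC1(O)C=C | intermediate
4 | 6,6-dimethyl-1-vinylcyclohex-1-ene | CC1(C)CCCC=C1C=C | intermediate
5 | tiglic aldehyde, (E)-2-methylbut-2-enal | C/C=C(\C)C=O | starting material
6 | (1S,2R,8aR)-1,2,5,5-tetramethyl-1,2,3,5,6,7,8,8a-octahydronaphthalene-1-carbaldehyde | C[C@@H]1CC=C2[C@@H](CCCC2(C)C)[C@]1(C=O)C | intermediate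
7 | 1-iodo-2,4,5-trimethoxybenzene | COc1cc(OC)c(OC)cc1I | starting material
8 | β-alanine imine of 6 (E) | C[C@@H]1CC=C2[C@@H](CCCC2(C)C)[C@]1(/C=N/CCC(O)=O)C | intermediate
9 | β-alanine imine of 10 (E) | C[C@@H]1CC=C2[C@@H](CCCC2(C)C)[C@]1(/C=N/CCC(O)=O)Cc1cc(OC)c(OC)cc1OC | intermediate
10 | (1S,2R,8aR)-2,5,5-trimethyl-1-[(2,4,5-trimethoxyphenyl)methyl]-1,2,3,5,6,7,8,8a-octahydronaphthalene-1-carbaldehyde | C[C@@H]1CC=C2[C@@H](CCCC2(C)C)[C@]1(C=O)Cc1cc(OC)c(OC)cc1OC | intermediate
11 | hydrazone of 10 (E) | C[C@@H]1CC=C2[C@@H](CCCC2(C)C)[C@]1(/C=N/N)Cc1cc(OC)c(OC)cc1OC | intermediate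
12 | (1R,2R,8aS)-1,2,5,5-tetramethyl-1-[(2,4,5-trimethoxyphenyl)methyl]-1,2,3,5,6,7,8,8a-octahydronaphthalene | C[C@@H]1CC=C2[C@@H](CCCC2(C)C)[C@]1(C)Cc1cc(OC)c(OC)cc1OC | intermediate
13 | 3-lithio derivative of 12 (lithium between the 2- and 4-methoxy groups) | C[C@@H]1CC=C2[C@@H](CCCC2(C)C)[C@]1(C)Cc1cc(OC)c(OC)c([Li])c1OC | intermediate
14 | 2,3,6-trimethoxy-5-{[(1R,2R,8aS)-1,2,5,5-tetramethyl-1,2,3,5,6,7,8,8a-octahydronaphthalen-1-yl]methyl}benzaldehyde | C[C@@H]1CC=C2[C@@H](CCCC2(C)C)[C@]1(C)Cc1cc(OC)c(OC)c(C=O)c1OC | intermediate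
15 | 2,3,6-trihydroxy-5-{[(1R,2R,8aS)-1,2,5,5-tetramethyl-1,2,3,5,6,7,8,8a-octahydronaphthalen-1-yl]methyl}benzaldehyde | C[C@@H]1CC=C2[C@@H](CCCC2(C)C)[C@]1(C)Cc1cc(O)c(O)c(C=O)c1O | intermediate
16 | cyclic phenylboronate of the catechol of 15 (2-phenyl-1,3,2-benzodioxaborole, free 5-OH) | C[C@@H]1CC=C2[C@@H](CCCC2(C)C)[C@]1(C)Cc1cc3OB(c4ccccc4)Oc3c(C=O)c1O | intermediate
17 | hydrogen sulfate of 16 | C[C@@H]1CC=C2[C@@H](CCCC2(C)C)[C@]1(C)Cc1cc3OB(c4ccccc4)Oc3c(C=O)c1OS(=O)(=O)O | intermediate
18 | 2-formyl-3,4-dihydroxy-6-{[(1R,2R,8aS)-1,2,5,5-tetramethyl-1,2,3,5,6,7,8,8a-octahydronaphthalen-1-yl]methyl}phenyl hydrogen sulfate | C[C@@H]1CC=C2[C@@H](CCCC2(C)C)[C@]1(C)Cc1cc(O)c(O)c(C=O)c1OS(=O)(=O)O | target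

**Totals**
Total step count: 8. Longest linear sequence: 8 (1 → 18).

**Three steps most likely to fail**

Step 4 (key arylation). The aryl iodide is ortho-substituted and very electron-rich, and the alkene could migrate in hot acidic (CF3)2CHOH/AcOH. The fallback puts the benzyl group into the dienophile instead of making it by C–H activation. It sets out from 7: a Heck reaction with allyl alcohol (Pd(OAc)2, NaHCO3, n-Bu4NCl, DMF, 50 °C) gives 3-(2,4,5-trimethoxyphenyl)propanal F3. A pyrrolidine/benzoic acid cross-aldol condensation with acetaldehyde then gives (E)-2-[(2,4,5-trimethoxyphenyl)methyl]but-2-enal F4. F4 is used as the dienophile with diene 4 under the step 3 catalyst (formyl endo, benzyl exo), and the route is rejoined at 10.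

Step 3 (Diels–Alder). Tiglic aldehyde is a sluggish trisubstituted dienophile, and the endo:exo ratio, the facial sense and the ee are not secured by close precedent. The fallback replaces catalyst control by a chiral acetal in an ionic Diels–Alder reaction. It sets out from 5: acetalisation with anti-pentane-2,4-diol (PPTS, benzene, Dean–Stark) gives 2-[(E)-but-2-en-2-yl]-trans-4,6-dimethyl-1,3-dioxane F1; the diol enantiomer is chosen so that the sequence delivers (1S,2R,8aR)-6. TMSOTf (10 mol%) with 2,6-di-tert-butyl-4-methylpyridine in CH2Cl2 at −78 °C ionises F1 to the vinyl oxocarbenium ion, which adds to diene 4 to give the trans-4,6-dimethyl-1,3-dioxan-2-yl acetal of 6, F2. Hydrolysis (aq HCl, THF) rejoins the route at 6.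

Step 8 (site-selective sulfation). Boronate masking may be incomplete, the remaining phenol is hindered and hydrogen-bonded to CHO, and 15 is air-sensitive. The fallback uses an isolable catechol protecting group. It sets out from 15: tBu2Si(OTf)2 with 2,6-lutidine in DMF at 0 °C gives the catechol di-tert-butylsilylene F5. SO3·NMe3 with Et3N in DMF at 50 °C gives its aryl sulfate F6. HF·pyridine in THF at 0 °C followed by the same cation exchange removes the silylene and rejoins the route at 18.

**Further compounds**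
F1 | step 3 | 2-[(E)-but-2-en-2-yl]-trans-4,6-dimethyl-1,3-dioxane (one enantiomer; the SMILES of F1 and F2 omit the stereocentres of the diol unit) | C/C=C(\C)C1OC(C)CC(C)O1
F2 | step 3 | trans-4,6-dimethyl-1,3-dioxan-2-yl acetal of 6 | C[C@@H]1CC=C2[C@@H](CCCC2(C)C)[C@]1(C3OC(C)CC(C)O3)C
F3 | step 4 | 3-(2,4,5-trimethoxyphenyl)propanal | O=CCCc1cc(OC)c(OC)cc1OC
F4 | step 4 | (E)-2-[(2,4,5-trimethoxyphenyl)methyl]but-2-enal | C/C=C(\Cc1cc(OC)c(OC)cc1OC)C=O
F5 | step 8 | catechol di-tert-butylsilylene of 15 | C[C@@H]1CC=C2[C@@H](CCCC2(C)C)[C@]1(C)Cc1cc3O[Si](C(C)(C)C)(C(C)(C)C)Oc3c(C=O)c1O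
F6 | step 8 | hydrogen sulfate of F5 | C[C@@H]1CC=C2[C@@H](CCCC2(C)C)[C@]1(C)Cc1cc3O[Si](C(C)(C)C)(C(C)(C)C)Oc3c(C=O)c1OS(=O)(=O)O
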